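## Structural features

The target is a 3,3a,4,5-tetrahydrobenzofuran-6(2H)-one. A dihydrofuran (ring A: O1, C2, C3, C3a, C7a) is fused along C3a–C7a to a cyclohexenone (ring B: C3a, C4, C5, C6, C7, C7a). O1, the C7=C7a double bond and the C6 ketone form a vinylogous ester that carries a further methoxy group on C7.

Three contiguous stereocentres lie in ring A: C2 (methyl, 2R), C3 (3,4,5-trimethoxyphenyl, 3S) and the quaternary ring-fusion carbon C3a (allyl, 3aS). Aryl is cis to allyl and methyl is trans to aryl. The fourth stereocentre, C5 (methoxy, 5S), stands alone in ring B, trans to allyl across C4.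

The fragile elements are the enol ether and vinylogous ester (acid), the base-epimerisable α-methoxy ketone centre C5, and the terminal allyl alkene, which rules out hydrogenation and unselective electrophilic oxidants.

The real difficulty is the all-carbon quaternary centre C3a, wedged between a benzylic stereocentre that cannot be epimerised and an enol ether carbon, with aryl on the more crowded side next to allyl. Ring B, by contrast, has the substitution pattern of a dearomatised 2,3-dialkoxybenzoic acid, so C3a can come from an ipso-alkylated arene.

The key step exploits the fact that O1–C2(H)(CH3) is an ethoxy group bound to C7a whose methylene carbon is the fifth atom counted from C3. A carbene at C3 can close ring A by taking up one of the methylene C–H bonds, forming C2–C3 and both ring-A stereocentres at once.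

## Logic of the disconnections

19 ⇒ 18. The O–CH3 bond of the C5 methoxy group is cut. Methylation is a mild last step for a molecule with an epimerisable α-oxygenated ketone, and it leaves an alcohol that comes directly from enolate oxidation. The forward step must etherify a hindered α-ketol without a base strong enough to enolise C5.

18 ⇒ 16. The C5–O bond is cut, leaving a C5 methylene next to the C6 ketone. C5 is the only enolisable position of 16, so the oxygen can be introduced through one unambiguous enolate, and one stereocentre disappears. The forward step must bring the oxidant to the face of C5 opposite the allyl group.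

16 ⇒ 15. The C–H bonds at C4 and C5 are removed to give the C4=C5 alkene of a cross-conjugated dienone. This is the oxidation state reached directly from a 1,4-diene. The forward reduction must touch only the disubstituted enone alkene, not the vinylogous ester alkene or the allyl group, which excludes hydrogenation.

15 ⇒ 14. The C6 carbonyl oxygen is removed, returning the doubly allylic C6 methylene of a cyclohexa-1,4-diene. Ring B then carries no carbonyl to disturb the nitrogen chemistry at C3, and the diene is what a Birch reduction delivers. The forward oxidation must select C6–H over the benzylic C3–H, the CH2 of the allyl group and the electron-rich enol ether.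

14 ⇒ 13. The C2–C3 bond is cut and ring A opens. C2 and its methyl group revert to the methylene and methyl of an ethoxy group on C7a, and C3 becomes a diazo-substituted carbon. This is the largest simplification of the route: one ring and two stereocentres disappear. The forward step must insert into one specific methylene C–H bond and place aryl cis to allyl and methyl trans to aryl.

13 ⇒ 12 ⇒ 11. The C3=N2 unit is traced back through the hydrazone to the C3 carbonyl group. An aryl ketone next to a quaternary carbon is robust and non-enolisable, whereas the diazo compound is made only just before use. The forward steps must condense a nitrogen nucleophile with a hindered ketone without acid strong enough to hydrolyse the two enol ethers, and then dehydrogenate without touching the diene.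

11 ⇒ 7 + 8. The C3–aryl bond is cut, giving an acyl donor at C3 and an aryl nucleophile (9, from 8). The route becomes convergent, and the amide that served as chiral controller doubles as the acylating group, so the auxiliary needs no separate removal. The forward step requires a single addition of 9 to a hindered tertiary amide.

7 ⇒ 4 + 5. The C3a–allyl bond is cut and ring B is re-aromatised: 7 is the ipso-allylated 1,4-dihydro form of 4. The quaternary stereocentre and the whole oxygenation pattern of ring B are reduced to a benzamide. The forward reductive alkylation must be ipso-selective, must not cleave the ortho C–O bond, and must be face-selective under control of the auxiliary.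

4 ⇒ 3 ⇒ 1 + 2. The O–ethyl bond and then the amide C–N bond are cut. Both pieces are commercial, and the ethyl group that later becomes C2 and its methyl is installed as a simple ether. The forward steps only require that the amide forms in the presence of the free phenol.

## Other disconnections considered

Alternative 1: The cut is C3a–C7a, with ring B assembled from a four-carbon squaric ester unit and a side-chain alkene that already carries C2 and C3.
- Forward key step: heating the 4-alkenyl-4-hydroxycyclobutenone A1 would open the four-membered ring (4π) to a dienylketene. Its ketene carbon (C7a) would close onto the fully substituted alkene terminus (C3a) in a 6π electrocyclisation, and tautomerisation would give ene-dione A2.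
- In its favour: ring B arrives with C5, C6, C7 and C7a all oxygenated, so no late C–H oxidation and no conjugate reduction are needed. The C2/C3 pair is set beforehand in an open chain by standard methods. No diazo compound is handled.
- Against it here: C3a would be created in a pericyclic closure whose facial sense is steered only by the neighbouring C3 centre, which is hard to predict. A geometrically pure trisubstituted alkenyl nucleophile bearing two stereocentres is needed. In A2 the two carbonyl groups and the two methoxy-bearing alkene carbons must then be told apart (C5 reduced and methylated, the C2 oxygen closed onto C7a, C6 unmasked as ketone).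
- Comparison: on the oxidation pattern of ring B and on the C2/C3 relationship this alternative is the better of the two. On mechanism it is at least the equal (a thermal cascade, no metal carbene). On C3a the chosen plan is stronger, since an auxiliary-controlled alkylation is more predictable. On step economy the chosen plan should be shorter, because the side-chain fragment and the endgame after A2 each cost several steps.

Alternative 2: The cuts are C3–aryl and C3a–C4, both made on the enantiopure butenolide A3.
- Forward key step: in one flask, copper-catalysed 1,4-addition of arylmagnesium bromide A4 to A3 would install aryl anti to the C2 methyl group. The enolate, held as its silyl ketene acetal, would then add to enone A5 anti to aryl (Mukaiyama–Michael), giving lactone A6 with the quaternary centre.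
- In its favour: every stereocentre of ring A follows from trans addition on a five-membered ring, relayed from one methyl-bearing centre of lactic acid origin, and this relay gives exactly methyl trans to aryl and allyl cis to aryl. An intramolecular Claisen condensation of the C7 enolate onto the lactone carbonyl, then recyclisation, would lead to 16, so the last two steps of the chosen route could be shared.
- Against it here: the quaternary carbon must form by Michael addition of a fully substituted, β-aryl ketene acetal to a polymerisation-prone enone. Conjugate addition to an α-substituted butenolide is slower than to the parent. The Claisen step must attack a neopentyl-type lactone carbonyl.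
- Comparison: on stereochemical security at C2, C3 and C3a this alternative is the better of the two, because it does not depend on the facial and methylene-hydrogen selectivity of a C–H insertion. On step count it is the equal or the better (about eight steps). The chosen plan is stronger in that its C–C bond formations (ipso-allylation, aryllithium addition) are sterically undemanding, so its risk is concentrated in selectivity rather than in conversion.

Alternative 3: The cuts are C3–aryl and C2–CH3, made across the alkene of the (Z)-alkenylboronate A7, which would come from the same Birch-type intermediate.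
- Forward key step: a methyl–lithium reagent would convert boron into its four-coordinate anion. Pd(OAc)2 with a MandyPhos ligand and aryl triflate A8 would then give an arylpalladium triflate that binds the alkene, methyl would migrate from boron to C2 anti to palladium, and reductive elimination would form C3–aryl, giving boronate A9.
- Onward path: oxidation with retention and acid-catalysed exchange of the C7a enol ether by the new hydroxyl would give 14.
- In its favour: the C2/C3 relationship is fixed stereospecifically by anti addition across an alkene of defined geometry, and the absolute sense is set by the ligand.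
- Against it here: the carbon that must receive aryl is neopentyl, next to the quaternary C3a; methyl is a reluctant migrating group; palladium may engage the 1,4-diene or the allyl group; ring closure needs acid in the presence of a second enol ether.
- Comparison: on the C2/C3 relationship this alternative is the better of the two. On C3 relative to C3a it is the equal, since both plans need the catalyst hand matched to the substrate. The endgame is identical. On steric feasibility and step economy the chosen plan is ahead, by about three steps.

Key step: step 7

Assumption 1: auxiliary 2 is taken to direct allylation of enolate 6 anti to its methoxymethyl arm (chelated potassium Z-enolate); the route is written for the enantiomer of 2 that gives the 1R centre of 7.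

Assumption 2: the hand of the PTAD catalyst is chosen as the one whose facial preference at C3 matches the substrate bias of 13.

## Route

Step 1
Reactants: 1 2-hydroxy-3-methoxybenzoic acid; 2 2-(methoxymethyl)pyrrolidine (the enantiomer that gives the drawn configuration of 7)
Product: 3 (2-hydroxy-3-methoxyphenyl)[2-(methoxymethyl)pyrrolidin-1-yl]methanone
Conditions: EDC·HCl, HOBt, i-Pr2NEt, CH2Cl2, 0 °C to rt
Reagents that add atoms: none
Why: Carbodiimide-mediated amide coupling through the HOBt ester; salicylic acids couple with secondary amines without phenol protection because any aryl ester formed is aminolysed in turn.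

Step 2
Reactants: 3 (2-hydroxy-3-methoxyphenyl)[2-(methoxymethyl)pyrrolidin-1-yl]methanone
Product: 4 (2-ethoxy-3-methoxyphenyl)[2-(methoxymethyl)pyrrolidin-1-yl]methanone
Conditions: EtI, K2CO3, DMF, 50 °C
Reagents that add atoms: iodoethane, CCI
Why: Williamson etherification of the phenoxide; the tertiary amide has no N–H, so only oxygen is alkylated, and the ethyl group placed here later becomes C2 and its methyl group.

Step 3
Reactants: 4 (2-ethoxy-3-methoxyphenyl)[2-(methoxymethyl)pyrrolidin-1-yl]methanone; 5 allyl bromide
Product: 7 [(1R)-1-allyl-2-ethoxy-3-methoxycyclohexa-2,5-dien-1-yl][2-(methoxymethyl)pyrrolidin-1-yl]methanone, via potassium amide enolate 6 (not isolated)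
Conditions: K (2.2 equiv), t-BuOH (1 equiv), NH3(l)/THF, −78 °C; piperylene; then 5, −78 °C
Reagents that add atoms: none
Why: Asymmetric Birch reduction–alkylation of a chiral 2-alkoxybenzamide: electron transfer and protonation para to the amide give the amide enolate, which is allylated at the ipso carbon on the face anti to the methoxymethyl arm of the chelated auxiliary, setting C3a; one equivalent of alcohol at −78 °C keeps the ortho C–O bond intact.

Step 4
Reactants: 7 [(1R)-1-allyl-2-ethoxy-3-methoxycyclohexa-2,5-dien-1-yl][2-(methoxymethyl)pyrrolidin-1-yl]methanone; 8 5-bromo-1,2,3-trimethoxybenzene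
Product: 11 [(1R)-1-allyl-2-ethoxy-3-methoxycyclohexa-2,5-dien-1-yl](3,4,5-trimethoxyphenyl)methanone, via 3,4,5-trimethoxyphenyllithium 9 (not isolated), via lithium hemiaminal 10 (not isolated)
Conditions: 8, n-BuLi, THF, −78 °C; then 7, −78 to 0 °C; then H2O
Reagents that add atoms: none
Why: Bromine–lithium exchange followed by addition of the unhindered aryllithium to the tertiary amide; the chelated lithium hemiaminal does not collapse before the quench, so the ketone never meets the nucleophile, and the auxiliary is released in the same operation.

Step 5
Reactants: 11 [(1R)-1-allyl-2-ethoxy-3-methoxycyclohexa-2,5-dien-1-yl](3,4,5-trimethoxyphenyl)methanone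
Product: 12 [(1S)-1-allyl-2-ethoxy-3-methoxycyclohexa-2,5-dien-1-yl](3,4,5-trimethoxyphenyl)methanone hydrazone
Conditions: N2H4·H2O (excess), AcOH (cat.), EtOH, 80 °C, degassed
Reagents that add atoms: hydrazine, NN
Why: Condensation to the N-unsubstituted hydrazone; with hydrazine in large excess the acetic acid is present only as hydrazinium acetate, too weak an acid to hydrolyse the enol ethers, and the excess also suppresses azine formation, while exclusion of air prevents diimide reduction of the allyl group.

Step 6
Reactants: 12 [(1S)-1-allyl-2-ethoxy-3-methoxycyclohexa-2,5-dien-1-yl](3,4,5-trimethoxyphenyl)methanone hydrazone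
Product: 13 (3S)-3-allyl-3-[diazo(3,4,5-trimethoxyphenyl)methyl]-2-ethoxy-1-methoxycyclohexa-1,4-diene
Conditions: activated MnO2, MgSO4, CH2Cl2, −20 to 0 °C, dark; cold filtration through Celite, solution used at once
Reagents that add atoms: none
Why: Dehydrogenation of the hydrazone to the aryl alkyl diazo compound, the usual entry to donor/donor carbenes; cold, dilute handling and immediate use keep the diazo group from adding as a 1,3-dipole to the neighbouring alkenes.

Step 7
Reactants: 13 (3S)-3-allyl-3-[diazo(3,4,5-trimethoxyphenyl)methyl]-2-ethoxy-1-methoxycyclohexa-1,4-diene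
Product: 14 (2R,3S,3aS)-3a-allyl-7-methoxy-2-methyl-3-(3,4,5-trimethoxyphenyl)-2,3,3a,6-tetrahydro-1-benzofuran
Conditions: Rh2(PTAD)4 (1 mol%, the matched enantiomer), CH2Cl2, slow addition of cold 13, −40 to 0 °C
Reagents that add atoms: none
Why: The dirhodium tetracarboxylate expels N2 from 13 to give an electrophilic aryl/alkyl (donor/donor) rhodium carbene at C3, which takes up one C–H bond of the OCH2 group on C7a (the C–O bond stays intact) in a hydride-transfer-like three-centre transition state, so that C2–C3 forms with retention at C2. The closest known reaction type is the dirhodium-catalysed intramolecular 1,5 C–H insertion of donor/donor carbenes next to an ether oxygen that gives 2,3-dihydrobenzofurans; here the oxygen belongs to an enol ether and the carbene carbon is flanked by a quaternary centre. Ring A closes in the 1,5 mode, with C3, C3a, C7a, O1 and C2 plus the migrating hydrogen forming a six-membered cyclic array. C3 is set by the face of the carbene that receives the hydrogen: C3a is flanked at this stage by the allyl CH2 and the sp2 C4–H, so the bulky dirhodium unit should lie next to the flat C4–H and away from the pseudo-axial allyl group, hydrogen then enters on that side and aryl ends cis to allyl, a modest bias that the hand of the PTAD ligands is chosen to reinforce. C2 is set by which of the two methylene hydrogens migrates: the methyl group has to turn away from the face already occupied by aryl and allyl, which gives methyl trans to aryl. This second requirement runs against the cis preference seen when the tether is a flat arene and is secured here only by the extra crowding around C3a, so it is the selectivity most at risk. Chemoselectivity is secured by the substrate: C3a has no hydrogen for a 1,2-shift, cyclopropanation of any of the three alkenes would give bicyclobutane- or bicyclopentane-type rings, the C7 methoxy group is held trans to C3a across the double bond, and slow addition of cold 13 to the catalyst outruns dipolar cycloaddition and azine formation.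

Step 8
Reactants: 14 (2R,3S,3aS)-3a-allyl-7-methoxy-2-methyl-3-(3,4,5-trimethoxyphenyl)-2,3,3a,6-tetrahydro-1-benzofuran
Product: 15 (2R,3S,3aS)-3a-allyl-7-methoxy-2-methyl-3-(3,4,5-trimethoxyphenyl)-3,3a-dihydro-1-benzofuran-6(2H)-one
Conditions: t-BuOOH (terminal oxidant), (C5H5NH)2Cr2O7 (mediator), Celite, benzene, rt
Reagents that add atoms: tert-butyl hydroperoxide, CC(C)(C)OO
Why: Chromium-mediated radical oxidation of the doubly allylic C6 methylene through a tert-butyl peroxide that loses tert-butanol, the established conversion of Birch-derived cyclohexa-1,4-dienes into cross-conjugated cyclohexadienones; the C6–H bonds are much weaker than the benzylic C3–H or the CH2 of the allyl group.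

Step 9
Reactants: 15 (2R,3S,3aS)-3a-allyl-7-methoxy-2-methyl-3-(3,4,5-trimethoxyphenyl)-3,3a-dihydro-1-benzofuran-6(2H)-one
Product: 16 (2R,3S,3aR)-3a-allyl-7-methoxy-2-methyl-3-(3,4,5-trimethoxyphenyl)-3,3a,4,5-tetrahydro-1-benzofuran-6(2H)-one
Conditions: [(Ph3P)CuH]6, H2O, benzene/THF, rt
Reagents that add atoms: none
Why: Copper hydride conjugate reduction: hydride adds to C4 of the disubstituted enone and the copper enolate is protonated at C5, whereas the tetrasubstituted, doubly oxygenated C7=C7a alkene of the vinylogous ester and the isolated allyl alkene do not react; the 3aR label reflects only a change of CIP priorities.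

Step 10
Reactants: 16 (2R,3S,3aR)-3a-allyl-7-methoxy-2-methyl-3-(3,4,5-trimethoxyphenyl)-3,3a,4,5-tetrahydro-1-benzofuran-6(2H)-one
Product: 18 (2R,3S,3aS,5S)-3a-allyl-5-hydroxy-7-methoxy-2-methyl-3-(3,4,5-trimethoxyphenyl)-3,3a,4,5-tetrahydro-1-benzofuran-6(2H)-one, via potassium dienolate 17 (not isolated)
Conditions: KN(SiMe3)2, THF, −78 °C; then 2-(phenylsulfonyl)-3-phenyloxaziridine, −78 °C; then H2O
Reagents that add atoms: 2-(phenylsulfonyl)-3-phenyloxaziridine, O=S(=O)(N1OC1c1ccccc1)c1ccccc1
Why: Enolate hydroxylation with an N-sulfonyloxaziridine: C5 is the only enolisable position, and the bulky oxidant should approach the dienolate anti to the pseudo-axial allyl group on C3a, which is 1,3 to C5, giving the alcohol trans to allyl (5S); the potassium enolate avoids addition to the sulfonimine by-product.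

Step 11
Reactants: 18 (2R,3S,3aS,5S)-3a-allyl-5-hydroxy-7-methoxy-2-methyl-3-(3,4,5-trimethoxyphenyl)-3,3a,4,5-tetrahydro-1-benzofuran-6(2H)-one
Product: 19 (2R,3S,3aS,5S)-3a-allyl-5,7-dimethoxy-2-methyl-3-(3,4,5-trimethoxyphenyl)-3,3a,4,5-tetrahydro-1-benzofuran-6(2H)-one
Conditions: MeI, Ag2O, 4 Å MS, CH2Cl2, 40 °C, dark
Reagents that add atoms: iodomethane, CI
Why: Purdie methylation: silver oxide activates iodomethane under near-neutral conditions, so the α-ketol is etherified without enolisation at C5 or α-ketol shift, and the methoxy group stays in the equatorial position trans to allyl.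

## Compound list

1 | 2-hydroxy-3-methoxybenzoic acid | COc1cccc(C(=O)O)c1O | starting material
2 | 2-(methoxymethyl)pyrrolidine (enantiopure; hand of the auxiliary not drawn here or in 3, 4, 6, 7 and 10) | COCC1CCCN1 | starting material
3 | (2-hydroxy-3-methoxyphenyl)[2-(methoxymethyl)pyrrolidin-1-yl]methanone | COc1cccc(C(=O)N2CCCC2COC)c1O | intermediate
4 | (2-ethoxy-3-methoxyphenyl)[2-(methoxymethyl)pyrrolidin-1-yl]methanone | CCOc1c(OC)cccc1C(=O)N1CCCC1COC | intermediate
5 | allyl bromide (3-bromoprop-1-ene) | C=CCBr | starting material
6 | potassium amide enolate of the 1,4-dihydro form of 4 | CCOC1=C(OC)CC=CC1=C([O-])N1CCCC1COC.[K+] | intermediate (not isolated)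
7 | [(1R)-1-allyl-2-ethoxy-3-methoxycyclohexa-2,5-dien-1-yl][2-(methoxymethyl)pyrrolidin-1-yl]methanone | C=CC[C@]1(C=CCC(OC)=C1OCC)C(=O)N1CCCC1COC | intermediate
8 | 5-bromo-1,2,3-trimethoxybenzene | COc1cc(Br)cc(OC)c1OC | starting material
9 | 3,4,5-trimethoxyphenyllithium | [Li]c1cc(OC)c(OC)c(OC)c1 | intermediate (not isolated)
10 | lithium hemiaminal from 7 and 9 (tetrahedral adduct, either configuration at the new carbon) | C=CC[C@]1(C=CCC(OC)=C1OCC)C([O-])(c1cc(OC)c(OC)c(OC)c1)N1CCCC1COC.[Li+] | intermediate (not isolated)
11 | [(1R)-1-allyl-2-ethoxy-3-methoxycyclohexa-2,5-dien-1-yl](3,4,5-trimethoxyphenyl)methanone | C=CC[C@]1(C=CCC(OC)=C1OCC)C(=O)c1cc(OC)c(OC)c(OC)c1 | intermediate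
12 | [(1S)-1-allyl-2-ethoxy-3-methoxycyclohexa-2,5-dien-1-yl](3,4,5-trimethoxyphenyl)methanone hydrazone | C=CC[C@]1(C=CCC(OC)=C1OCC)C(=NN)c1cc(OC)c(OC)c(OC)c1 | intermediate
13 | (3S)-3-allyl-3-[diazo(3,4,5-trimethoxyphenyl)methyl]-2-ethoxy-1-methoxycyclohexa-1,4-diene | C=CC[C@]1(C=CCC(OC)=C1OCC)C(=[N+]=[N-])c1cc(OC)c(OC)c(OC)c1 | intermediate
14 | (2R,3S,3aS)-3a-allyl-7-methoxy-2-methyl-3-(3,4,5-trimethoxyphenyl)-2,3,3a,6-tetrahydro-1-benzofuran | C=CC[C@@]12C=CCC(OC)=C1O[C@H](C)[C@H]2c1cc(OC)c(OC)c(OC)c1 | intermediate
15 | (2R,3S,3aS)-3a-allyl-7-methoxy-2-methyl-3-(3,4,5-trimethoxyphenyl)-3,3a-dihydro-1-benzofuran-6(2H)-one | C=CC[C@@]12C=CC(=O)C(OC)=C1O[C@H](C)[C@H]2c1cc(OC)c(OC)c(OC)c1 | intermediate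
16 | (2R,3S,3aR)-3a-allyl-7-methoxy-2-methyl-3-(3,4,5-trimethoxyphenyl)-3,3a,4,5-tetrahydro-1-benzofuran-6(2H)-one | C=CC[C@@]12CCC(=O)C(OC)=C1O[C@H](C)[C@H]2c1cc(OC)c(OC)c(OC)c1 | intermediate
17 | potassium dienolate of 16 (C5=C6 enolate) | C=CC[C@@]12CC=C([O-])C(OC)=C1O[C@H](C)[C@H]2c1cc(OC)c(OC)c(OC)c1.[K+] | intermediate (not isolated)
18 | (2R,3S,3aS,5S)-3a-allyl-5-hydroxy-7-methoxy-2-methyl-3-(3,4,5-trimethoxyphenyl)-3,3a,4,5-tetrahydro-1-benzofuran-6(2H)-one | C=CC[C@@]12C[C@H](O)C(=O)C(OC)=C1O[C@H](C)[C@H]2c1cc(OC)c(OC)c(OC)c1 | intermediate
19 | (2R,3S,3aS,5S)-3a-allyl-5,7-dimethoxy-2-methyl-3-(3,4,5-trimethoxyphenyl)-3,3a,4,5-tetrahydro-1-benzofuran-6(2H)-one | C=CC[C@@]12C[C@H](OC)C(=O)C(OC)=C1O[C@H](C)[C@H]2c1cc(OC)c(OC)c(OC)c1 | target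

## Step count and least certain steps

Total step count: 11. Longest linear sequence: 11 steps, from 1; compounds 2, 5 and 8 enter without prior steps.

Step 7 (key step). The most likely failure is stereochemical. The methylene hydrogen that migrates may be the one that leaves methyl cis to aryl, the mode preferred when such insertions run on flat aryl ethers, or hydrogen may be delivered to C3 from the allyl face. In addition, the diazo group may add as a 1,3-dipole to the ring or allyl alkenes before the catalyst converts it.

Fallback: the cis mode at C2 is accepted and C2 is inverted afterwards by ring opening and SN2 reclosure. Setting out from 13, the insertion (same catalyst or Rh2(OPiv)4) would give the C2-epimeric tetrahydrobenzofuran F1. The conditions of steps 8 and 9 would carry it to the C2-epimeric dienone F2 and the C2-epimeric enone F3. LiOH in aqueous THF, then buffered acidification, would hydrolyse the vinylogous ester and open ring A to the hydroxy dione F4. Mitsunobu cyclisation (PPh3, DIAD, THF, 0 °C) would then alkylate the enol oxygen on C7a with inversion at C2 and return to the route at 16.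

Step 5. Condensation at a ketone flanked by a quaternary carbon may stall, and forcing it risks hydrolysis of the enol ethers or diimide reduction of the allyl group.

Fallback: the C=N bond is formed by an irreversible silyl-transfer condensation and oxidised without passing through the free hydrazone. Setting out from 11, 1,2-bis(tert-butyldimethylsilyl)hydrazine with Sc(OTf)3 (cat.) would give the N-silyl hydrazone F5. PhIF2 with 2-chloropyridine in CH2Cl2 at −78 °C would convert it directly into the diazo compound, returning to the route at 13.

Step 4. The aryllithium may fail to add to the hindered, chelated amide carbonyl, or may act as a base towards the doubly allylic C6 methylene, leading to isomerisation of the diene.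

Fallback: the acyl carbon is taken to the aldehyde oxidation state before the aryl group is introduced. Setting out from 7, LiNH2BH3 in THF would reduce the amide to the primary alcohol F6. Dess–Martin oxidation (pyridine buffer) would give the aldehyde F7, addition of 9 at −78 °C the secondary carbinol F8, and a second Dess–Martin oxidation would return to the route at 11.

Step 10. The oxygen transfer may show poor facial selectivity at C5, because the directing allyl group is two atoms away, and the enolate may be partly consumed by the sulfonimine by-product.

Fallback: C5 is placed under thermodynamic instead of kinetic control. Setting out from 16, the hydroxylation mixture containing the C5-epimeric alcohol F9 would be methylated as in step 11, giving 19 together with the C5-epimeric methyl ether F10. Equilibration with DBU in toluene at rt should drain F10 into the isomer with the equatorial methoxy group trans to the pseudo-axial allyl group, returning to the route at 19.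

## Further compounds

F1 | step 7 | (2S,3S,3aS)-3a-allyl-7-methoxy-2-methyl-3-(3,4,5-trimethoxyphenyl)-2,3,3a,6-tetrahydro-1-benzofuran (C2 epimer of 14) | C=CC[C@@]12C=CCC(OC)=C1O[C@@H](C)[C@H]2c1cc(OC)c(OC)c(OC)c1
F2 | step 7 | (2S,3S,3aS)-3a-allyl-7-methoxy-2-methyl-3-(3,4,5-trimethoxyphenyl)-3,3a-dihydro-1-benzofuran-6(2H)-one (C2 epimer of 15) | C=CC[C@@]12C=CC(=O)C(OC)=C1O[C@@H](C)[C@H]2c1cc(OC)c(OC)c(OC)c1
F3 | step 7 | (2S,3S,3aR)-3a-allyl-7-methoxy-2-methyl-3-(3,4,5-trimethoxyphenyl)-3,3a,4,5-tetrahydro-1-benzofuran-6(2H)-one (C2 epimer of 16) | C=CC[C@@]12CCC(=O)C(OC)=C1O[C@@H](C)[C@H]2c1cc(OC)c(OC)c(OC)c1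
F4 | step 7 | (4R)-4-allyl-4-[(1S,2S)-2-hydroxy-1-(3,4,5-trimethoxyphenyl)propyl]-2-methoxycyclohexane-1,3-dione (enolised) | C=CC[C@]1(CCC(=O)C(OC)C1=O)[C@@H]([C@H](C)O)c1cc(OC)c(OC)c(OC)c1
F5 | step 5 | N-(tert-butyldimethylsilyl)hydrazone of 11 | C=CC[C@]1(C=CCC(OC)=C1OCC)C(=NN[Si](C)(C)C(C)(C)C)c1cc(OC)c(OC)c(OC)c1
F6 | step 4 | [(1S)-1-allyl-2-ethoxy-3-methoxycyclohexa-2,5-dien-1-yl]methanol | C=CC[C@]1(C=CCC(OC)=C1OCC)CO
F7 | step 4 | (1R)-1-allyl-2-ethoxy-3-methoxycyclohexa-2,5-diene-1-carbaldehyde | C=CC[C@]1(C=CCC(OC)=C1OCC)C=O
F8 | step 4 | [(1S)-1-allyl-2-ethoxy-3-methoxycyclohexa-2,5-dien-1-yl](3,4,5-trimethoxyphenyl)methanol (either carbinol configuration) | C=CC[C@]1(C=CCC(OC)=C1OCC)C(O)c1cc(OC)c(OC)c(OC)c1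
F9 | step 10 | (2R,3S,3aS,5R)-3a-allyl-5-hydroxy-7-methoxy-2-methyl-3-(3,4,5-trimethoxyphenyl)-3,3a,4,5-tetrahydro-1-benzofuran-6(2H)-one (C5 epimer of 18) | C=CC[C@@]12C[C@@H](O)C(=O)C(OC)=C1O[C@H](C)[C@H]2c1cc(OC)c(OC)c(OC)c1
F10 | step 10 | (2R,3S,3aS,5R)-3a-allyl-5,7-dimethoxy-2-methyl-3-(3,4,5-trimethoxyphenyl)-3,3a,4,5-tetrahydro-1-benzofuran-6(2H)-one (C5 epimer of 19) | C=CC[C@@]12C[C@@H](OC)C(=O)C(OC)=C1O[C@H](C)[C@H]2c1cc(OC)c(OC)c(OC)c1
A1 | alternative 1 | 4-hydroxy-2,3-dimethoxy-4-[(1E)-2-allyl-3-(3,4,5-trimethoxyphenyl)-4-(triethylsilyloxy)pent-1-en-1-yl]cyclobut-2-en-1-one, C2 and C3 as in the target | C=CC/C(=C\C1(O)C(OC)=C(OC)C1=O)[C@H](c1cc(OC)c(OC)c(OC)c1)[C@@H](C)O[Si](CC)(CC)CC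
A2 | alternative 1 | 5-allyl-2,3-dimethoxy-5-[2-(triethylsilyloxy)-1-(3,4,5-trimethoxyphenyl)propyl]cyclohex-2-ene-1,4-dione, C2, C3 and C3a as in the target | C=CC[C@]1(CC(=O)C(OC)=C(OC)C1=O)[C@H](c1cc(OC)c(OC)c(OC)c1)[C@@H](C)O[Si](CC)(CC)CC
A3 | alternative 2 | (5R)-3-allyl-5-methylfuran-2(5H)-one | C=CCC1=C[C@@H](C)OC1=O
A4 | alternative 2 | 3,4,5-trimethoxyphenylmagnesium bromide | COc1cc([Mg]Br)cc(OC)c1OC
A5 | alternative 2 | 1-methoxybut-3-en-2-one | C=CC(=O)COC
A6 | alternative 2 | (3R,4S,5R)-3-allyl-3-(4-methoxy-3-oxobutyl)-5-methyl-4-(3,4,5-trimethoxyphenyl)dihydrofuran-2(3H)-one | C=CC[C@@]1(CCC(=O)COC)C(=O)O[C@H](C)[C@H]1c1cc(OC)c(OC)c(OC)c1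
A7 | alternative 3 | 2-[(Z)-2-(1-allyl-2,3-dimethoxycyclohexa-2,5-dien-1-yl)ethenyl]-4,4,5,5-tetramethyl-1,3,2-dioxaborolane, quaternary carbon as C3a of the target | C=CC[C@]1(C=CCC(OC)=C1OC)/C=C\B1OC(C)(C)C(C)(C)O1
A8 | alternative 3 | 3,4,5-trimethoxyphenyl trifluoromethanesulfonate | COc1cc(OS(=O)(=O)C(F)(F)F)cc(OC)c1OC
A9 | alternative 3 | 2-[1-(1-allyl-2,3-dimethoxycyclohexa-2,5-dien-1-yl)-1-(3,4,5-trimethoxyphenyl)propan-2-yl]-4,4,5,5-tetramethyl-1,3,2-dioxaborolane, C2, C3 and C3a as in the target after oxidation | C=CC[C@]1(C=CCC(OC)=C1OC)[C@H](c1cc(OC)c(OC)c(OC)c1)[C@@H](C)B1OC(C)(C)C(C)(C)O1
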